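**Plan**
- Cuts: in the cyclohexadienone ring (C1 = ring C=O, C2 bears the CH2 bridge, C4 = CMe2, C6 bears the isobutyryl group) the bonds C1–C6 and C3–C4 are cut together. Then follow the two bonds of the CH2 bridge, the pyran ring and the aryl ketone.
- Enabling feature: C4(Me2), C5(OH), C6 and the isobutyryl group on C6 together form the skeleton of one symmetric molecule, 2,6-dimethylheptane-3,5-dione. C1, C2 and C3 are a malonyl unit that carries the CH2–aryl group.
- Helper ring: the C7 hydroxyl of the chromene lies ortho to the bridge at C8. It can hold one malonyl carbonyl as a six-membered aryl lactone, a ring absent from the target, while the other carbonyl is an acid chloride. This tells the two acylations apart, masks the phenol and supplies the leaving group.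
- Forward order: acylated benzene ring, then the pyran ring, then the helper lactone ring (three-component condensation at C8). A formal [3+3] annulation with the bis(silyl enol ether) of the diketone follows. It builds the carbocycle, its quaternary carbon and its acyl side chain, opens the lactone and gives the target directly.
- Stereochemistry: the target has no stereocentre. The only one on the way (C3 of the lactone, racemic and labile) is lost by enolisation in the last step.

Key step: step 6

Assumption: each β-tricarbonyl or enol unit is drawn as one tautomer, and the enol ether double bond of 13 and 14 is drawn Z, although its geometry has no bearing on the outcome.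

**Step 1**
Reactants: 1 phloroglucinol; 2 isobutyryl chloride
Product: 3 2-methyl-1-(2,4,6-trihydroxyphenyl)propan-1-one
Conditions: AlCl3 (3.5 equiv), PhNO2/CH2Cl2, 0 → 45 °C; ice/1 M HCl
Reagents that add atoms: none
Why: Friedel–Crafts C-acylation of the very electron-rich ring should stop after one acyl group, because the chelated aryl ketone deactivates the ring.

**Step 2**
Reactants: 3 2-methyl-1-(2,4,6-trihydroxyphenyl)propan-1-one; 4 3-methylbut-2-enal
Product: 5 1-(5,7-dihydroxy-2,2-dimethyl-2H-chromen-6-yl)-2-methylpropan-1-one
Conditions: 4 (1.1 equiv), ethylenediammonium diacetate (20 mol %), MeCN, reflux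
Reagents that add atoms: none
Why: Knoevenagel-type condensation of the iminium ion of 4 at a free ring carbon gives an ortho-quinone methide that closes by oxa-6π electrocyclisation; closure through the unchelated oxygen para to the ketone gives 5, and the 8-acyl isomer from closure through an ortho oxygen is removed by chromatography.

**Step 3**
Reactants: 5 1-(5,7-dihydroxy-2,2-dimethyl-2H-chromen-6-yl)-2-methylpropan-1-one; 6 formaldehyde; 7 2,2-dimethyl-1,3-dioxane-4,6-dione (Meldrum's acid)
Product: 10 racemic lactone acid (bridge C8–CH2–CH(CO2H)–C(=O)–O–C7 on chromene 5), via methylidene dioxanedione 8 (not isolated), via benzylated dioxanedione 9 (not isolated)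
Conditions: 37% aq. CH2O (1.1 equiv), 7 (1.1 equiv), DL-proline (10 mol %), MeCN, rt; then 55 °C
Reagents that add atoms: none
Why: In this Yonemitsu-type three-component condensation the Knoevenagel product 8 is a very strong Michael acceptor that alkylates the only free ring carbon (C8) of 5, and in adduct 9 the neighbouring C7 hydroxyl attacks one dioxanedione carbonyl (6-exo-trig) with loss of acetone, the new C3 centre being racemic and of no consequence.

**Step 4**
Reactants: 10 racemic lactone acid
Product: 11 racemic lactone acid chloride (CO2H of 10 changed to COCl)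
Conditions: 1-chloro-N,N,2-trimethylprop-1-en-1-amine (1.05 equiv), CH2Cl2, 0 °C → rt; concentrated and used crude
Reagents that add atoms: 1-chloro-N,N,2-trimethylprop-1-en-1-amine, CC(C)=C(Cl)N(C)C
Why: Acid chloride formation with an α-chloroenamine runs under neutral conditions without free HCl, so the acid-sensitive chromene alkene, the lactone and the chelated C5 phenol should be left alone.

**Step 5**
Reactants: 12 2,6-dimethylheptane-3,5-dione
Product: 13 (4Z)-2,6-dimethyl-3,5-bis(trimethylsilyloxy)hepta-2,4-diene
Conditions: TMSOTf (2.3 equiv), Et3N (3 equiv), Et2O, 0 °C → rt; salt layer separated, distillation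
Reagents that add atoms: trimethylsilyl trifluoromethanesulfonate (TMSOTf), C[Si](C)(C)OS(=O)(=O)C(F)(F)F
Why: Double soft enolisation and O-silylation of a 1,3-diketone with TMSOTf/Et3N is the known one-step route to 1,3-bis(silyloxy)-1,3-dienes, and the symmetry of 12 allows only one constitution.

**Step 6**
Reactants: 11 racemic lactone acid chloride; 13 (4Z)-2,6-dimethyl-3,5-bis(trimethylsilyloxy)hepta-2,4-diene
Product: 15 2-{[5,7-dihydroxy-2,2-dimethyl-6-(2-methylpropanoyl)-2H-chromen-8-yl]methyl}-3,5-dihydroxy-4,4-dimethyl-6-(2-methylpropanoyl)cyclohexa-2,5-dien-1-one (target), via keto lactone 14 (not isolated)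
Conditions: 13 (1.5 equiv), CH2Cl2, −78 °C → rt; then Et3N (4 equiv), DMAP (20 mol %), rt → 40 °C; 1 M HCl work-up
Reagents that add atoms: none
Why: Proposed new method: the tetrasubstituted terminus of bis(silyloxy)diene 13 attacks the acid chloride carbon of 11 with loss of Me3SiCl and sets the quaternary C3–C4 bond (14); once Et3N/DMAP has stripped the labile vinylogous silyl ester, the central carbon of the freed 1,3-diketone enolate attacks the lactone carbonyl (directly or via the acylketene from E1cB loss of the phenoxide), forms C1–C6, expels the C7 phenoxide and so closes the carbocycle and opens the helper ring in one event. The closest known reaction types are the Effenberger α,α'-annulation of silyl enol ethers with malonyl dichloride, the γ-acylation of 1,3-bis(silyl enol ethers) with acid chlorides and the Claisen (Dieckmann) cyclisation of 3,5,7-triketo esters to acylphloroglucinols; new is their union in a formal [3+3] reaction on a malonyl unit whose ends are differentiated as acid chloride and aryl lactone. The single ring that forms closes in the 6-(enolexo)-exo-trig mode, helped by the gem-dimethyl group, and no stereocentre is created, since the labile C3 centre of 11 is lost on enolisation. Site selectivity (terminal against central carbon of 13) should follow from the larger HOMO coefficient at the diene terminus and from the conjugated β-silyloxy enone that only this attack leaves, while the symmetry of 12 makes both termini equal so that no regioisomer can arise. C- against O-acylation in the second stage is under thermodynamic control, because DMAP returns any enol lactone to the acyl pool and the product is drained off as its strongly stabilised vinylogous acid anion, the lactone itself being an active ester of an acidic acylphenol. The aryl ketone, the chelated C5 hydroxyl and the chromene alkene should be inert to these nearly neutral and then mildly basic conditions.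

**Compound list**
1 | phloroglucinol | Oc1cc(O)cc(O)c1 | starting material
2 | isobutyryl chloride | CC(C)C(=O)Cl | starting material
3 | 2-methyl-1-(2,4,6-trihydroxyphenyl)propan-1-one | CC(C)C(=O)c1c(O)cc(O)cc1O | intermediate
4 | 3-methylbut-2-enal | CC(C)=CC=O | starting material
5 | 1-(5,7-dihydroxy-2,2-dimethyl-2H-chromen-6-yl)-2-methylpropan-1-one | CC(C)C(=O)c1c(O)cc2OC(C)(C)C=Cc2c1O | intermediate
6 | formaldehyde | C=O | starting material
7 | 2,2-dimethyl-1,3-dioxane-4,6-dione (Meldrum's acid) | CC1(C)OC(=O)CC(=O)O1 | starting material
8 | 2,2-dimethyl-5-methylidene-1,3-dioxane-4,6-dione | C=C1C(=O)OC(C)(C)OC1=O | intermediate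
9 | 5-{[5,7-dihydroxy-2,2-dimethyl-6-(2-methylpropanoyl)-2H-chromen-8-yl]methyl}-2,2-dimethyl-1,3-dioxane-4,6-dione | CC(C)C(=O)c1c(O)c(CC3C(=O)OC(C)(C)OC3=O)c2OC(C)(C)C=Cc2c1O | intermediate
10 | racemic lactone acid: 7-hydroxy-8-isobutyryl-2-oxochroman-3-carboxylic acid with a 2,2-dimethyl-2H-pyran ring fused at C5 (O) and C6 (CH=) of the chroman | CC(C)C(=O)c1c(O)c2C=CC(C)(C)Oc2c2CC(C(=O)O)C(=O)Oc12 | intermediate
11 | racemic lactone acid chloride (COCl in place of CO2H of 10) | CC(C)C(=O)c1c(O)c2C=CC(C)(C)Oc2c2CC(C(=O)Cl)C(=O)Oc12 | intermediate
12 | 2,6-dimethylheptane-3,5-dione | CC(C)C(=O)CC(=O)C(C)C | starting material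
13 | (4Z)-2,6-dimethyl-3,5-bis(trimethylsilyloxy)hepta-2,4-diene | CC(C)/C(O[Si](C)(C)C)=C/C(O[Si](C)(C)C)=C(C)C | intermediate
14 | racemic keto lactone: lactone of 10 bearing at C3 a (4Z)-2,2,6-trimethyl-3-oxo-5-(trimethylsilyloxy)hept-4-enoyl group in place of CO2H | CC(C)/C(O[Si](C)(C)C)=C/C(=O)C(C)(C)C(=O)C1Cc2c(OC1=O)c(C(=O)C(C)C)c(O)c1C=CC(C)(C)Oc21 | intermediate
15 | 2-{[5,7-dihydroxy-2,2-dimethyl-6-(2-methylpropanoyl)-2H-chromen-8-yl]methyl}-3,5-dihydroxy-4,4-dimethyl-6-(2-methylpropanoyl)cyclohexa-2,5-dien-1-one | CC(C)C(=O)C1=C(O)C(C)(C)C(O)=C(Cc2c(O)c(C(=O)C(C)C)c(O)c3c2OC(C)(C)C=C3)C1=O | target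

**Total step count:** 6. **Longest linear sequence:** 5 steps (1, 2, 3, 4, 6) from phloroglucinol. Step 5 is a one-step side branch.

**Steps most likely to fail**

1. Step 6.
   - What may go wrong: the hindered diene terminus may lose out to acylation at the central carbon or at oxygen. The acid chloride may drift into ketene oligomerisation. The second closure may stop at an enol lactone that does not revert. The methylene bridge may scramble by retro-Michael cleavage under base.
   - Fallback (known chemistry; it gives up the ring construction and dearomatises instead): it sets out from 3 and 5 and rejoins the route at 15. Double C-methylation of 3 at one ring carbon (MeI, NaOMe, MeOH) is the known route to 2-isobutyryl-3,5-dihydroxy-4,4-dimethylcyclohexa-2,5-dien-1-one (isobutyrylfilicinic acid) F1. F1 and chromene 5 are then joined at their free ring carbons with aqueous formaldehyde and mild base, the classical methylene bridging of acylphloroglucinols. The two symmetric dimers are removed by chromatography to reach 15.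

2. Step 3.
   - What may go wrong: formaldehyde may bridge two molecules of 5 before the dioxanedione is taken up. The malonic half acid may lose CO2 prematurely during lactonisation.
   - Fallback: it sets out from 5 and returns at 10. Vilsmeier–Haack formylation (POCl3, DMF, then water) at the only free position gives 5,7-dihydroxy-2,2-dimethyl-6-(2-methylpropanoyl)-2H-chromene-8-carbaldehyde F2. Knoevenagel condensation of F2 with 7 (piperidinium acetate cat., EtOH) and spontaneous lactonisation gives the robust coumarin-3-carboxylic acid analogue of 10 (C3=C4 double bond) F3. Its alkylidene malonate unit is reduced in the 1,4 sense with NaBH4 (THF/EtOH, 0 °C) to 10.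

3. Step 2.
   - What may go wrong: the electrocyclisation may show poor regioselectivity between the para and ortho oxygens. A second chromene ring may also form.
   - Fallback: it sets out from 3 and returns at 5. The most acidic, unchelated para hydroxyl is alkylated with 3-chloro-3-methylbut-1-yne (DBU, CuCl2 cat., MeCN, 0 °C) to give 1-[2,6-dihydroxy-4-(2-methylbut-3-yn-2-yloxy)phenyl]-2-methylpropan-1-one F4. The two ortho hydroxyls are masked (Ac2O, pyridine) as the diacetate of F4, F5. Heating in xylene (140 °C) then triggers the aryl propargyl ether Claisen rearrangement, [1,5]-H shift and oxa-6π closure. Only the para oxygen carries a hydrogen at that stage, so the product is the 5,7-diacetate of chromene 5, F6. Methanolysis (K2CO3, MeOH, rt) gives 5.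

**Further compounds**
F1 | step 6 | 2-isobutyryl-3,5-dihydroxy-4,4-dimethylcyclohexa-2,5-dien-1-one (isobutyrylfilicinic acid) | CC(C)C(=O)C1=C(O)C(C)(C)C(O)=CC1=O
F2 | step 3 | 5,7-dihydroxy-2,2-dimethyl-6-(2-methylpropanoyl)-2H-chromene-8-carbaldehyde | CC(C)C(=O)c1c(O)c(C=O)c2OC(C)(C)C=Cc2c1O
F3 | step 3 | coumarin-3-carboxylic acid analogue of 10 (C3=C4 double bond) | CC(C)C(=O)c1c(O)c2C=CC(C)(C)Oc2c2C=C(C(=O)O)C(=O)Oc12
F4 | step 2 | 1-[2,6-dihydroxy-4-(2-methylbut-3-yn-2-yloxy)phenyl]-2-methylpropan-1-one | CC(C)C(=O)c1c(O)cc(OC(C)(C)C#C)cc1O
F5 | step 2 | diacetate of F4 | CC(C)C(=O)c1c(OC(C)=O)cc(OC(C)(C)C#C)cc1OC(C)=O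
F6 | step 2 | 5,7-diacetate of chromene 5 | CC(C)C(=O)c1c(OC(C)=O)cc2OC(C)(C)C=Cc2c1OC(C)=O
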